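**Strategy.** The central ring of vidalol B alternates oxygen-bearing carbons (C2, C4, C6) with carbons bearing a benzyl group (C1, C5) or bromine (C3), i.e. three head-to-tail C≡C–O units. The route therefore disconnects that ring into three ynol ethers: a rhodium-catalysed [2+2+2] cross-cyclotrimerisation of two molecules of a 2,3-dibromo-4,5-dimethoxybenzyl-substituted ethyl ynol ether with one ethoxyacetylene should form bonds C6–C1, C4–C5 and C2–C3, closing the ring with both benzyl arms and all three oxygens in place. The precursor is reached from vanillin by standard steps; afterwards only C3 bromination and global ether cleavage remain.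

Key step: step 6

**Remarks on the chemistry**
- Vidalol B is achiral, so no stereocentre has to be set; racemic BINAP is sufficient.
- Central-ring numbering used throughout: C1 and C5 carry the benzyl groups, C2, C4 and C6 the oxygens, C3 the bromine (hydrogen until step 7).
- The ynol ether carries the 2,3-dibromo-4,5-dimethoxybenzyl group: the benzylic carbon is flanked by C–Br and C–H, with the methoxy groups para and meta to it. Its systematic name is therefore 2,3-dibromo-1-(3-ethoxyprop-2-yn-1-yl)-4,5-dimethoxybenzene.
- The O-ethyl groups are kept on all three alkynes and the O-methyl groups on the outer rings. Ethyl ynol ethers are stable at room temperature, and all seven alkyl ethers fall in one final operation.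
- Catalyst-bound rhodacycles of step 6 are treated as species of the catalytic cycle and are not numbered.

**Route**

Step 1
Reactants: 1 vanillin
Product: 3 2,3-dibromo-4-hydroxy-5-methoxybenzaldehyde (5,6-dibromovanillin), via 5-bromovanillin 2 (not isolated)
Conditions: Br2 (1.05 equiv), AcOH, rt; then Fe powder (cat.), Br2 (1.2 equiv), rt to 50 °C
Reagents that add atoms: bromine, BrBr
Why: Electrophilic aromatic bromination: the first bromine enters ortho to the free phenol and the second, with FeBr3 formed from the iron, enters para to the methoxy group, the established outcome for vanillin, while the position wedged between CHO and OMe stays free.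

Step 2
Reactants: 3 2,3-dibromo-4-hydroxy-5-methoxybenzaldehyde
Product: 4 2,3-dibromo-4,5-dimethoxybenzaldehyde
Conditions: MeI, K2CO3, DMF, rt
Reagents that add atoms: iodomethane, CI
Why: Williamson ether synthesis: the acidic ortho-brominated phenoxide attacks iodomethane by SN2 while the aldehyde and aryl bromides are inert.

Step 3
Reactants: 4 2,3-dibromo-4,5-dimethoxybenzaldehyde
Product: 5 (2,3-dibromo-4,5-dimethoxyphenyl)methanol
Conditions: NaBH4, MeOH/THF, 0 °C
Reagents that add atoms: none
Why: Hydride reduction of an aldehyde with NaBH4, chemoselective in the presence of aryl bromides and aryl ethers.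

Step 4
Reactants: 5 (2,3-dibromo-4,5-dimethoxyphenyl)methanol
Product: 6 2,3-dibromo-1-(bromomethyl)-4,5-dimethoxybenzene
Conditions: PBr3, CH2Cl2, 0 °C to rt
Reagents that add atoms: phosphorus tribromide, BrP(Br)Br
Why: Conversion of a benzylic alcohol to the bromide with PBr3 (SN2 displacement of the phosphite ester by bromide), which leaves aryl methyl ethers untouched at this temperature.

Step 5
Reactants: 6 2,3-dibromo-1-(bromomethyl)-4,5-dimethoxybenzene; 7 ethoxyacetylene
Product: 9 2,3-dibromo-1-(3-ethoxyprop-2-yn-1-yl)-4,5-dimethoxybenzene, via lithium ethoxyacetylide 8 (not isolated)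
Conditions: 7 (1.5 equiv), n-BuLi (1.4 equiv), THF, −78 °C; then 6, DMPU, −78 to 0 °C; NaHCO3 work-up, Et3N-deactivated silica
Reagents that add atoms: n-butyllithium, [Li]CCCC (supplies only the lithium of intermediate 8)
Why: SN2 alkylation of a lithium acetylide by a primary benzylic bromide, accelerated by DMPU; the alkyne is kept in excess over n-BuLi so that no alkyllithium remains to exchange with the aryl bromides, which the acetylide itself does not attack.

Step 6
Reactants: 9 2,3-dibromo-1-(3-ethoxyprop-2-yn-1-yl)-4,5-dimethoxybenzene (two molecules); 7 ethoxyacetylene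
Product: 10 2,4-bis[(2,3-dibromo-4,5-dimethoxyphenyl)methyl]-1,3,5-triethoxybenzene
Conditions: [Rh(cod)2]BF4 (10 mol%), rac-BINAP (10 mol%), CH2Cl2, H2 (1 atm, 30 min) then Ar purge; 9 (2.0 equiv); 7 (1.0 equiv in CH2Cl2, syringe pump over 6 h), rt
Reagents that add atoms: none
Why: Proposed new method: two molecules of 9 should undergo oxidative cyclisation at cationic monovalent rhodium to a rhodacyclopentadiene of trivalent rhodium (bond C6–C1), ethoxyacetylene 7 then inserts into the Rh–C5 bond (bond C4–C5) to give a rhodacycloheptatriene, and reductive elimination forms C2–C3 and releases the arene; the closest known reaction type is the cationic rhodium/bisphosphine-catalysed [2+2+2] cyclotrimerisation of alkynes, including regioselective homotrimerisation of alkynyl ethers, whereas a 2:1 cross-trimerisation of an internal with a terminal ynol ether has not been shown. The only ring closed is the central benzene ring, formed by [2+2+2] cycloaddition whose last bond (C2–C3) is made by C(sp2)–C(sp2) reductive elimination from the seven-membered metallacycle. No stereocentre is created. Head-to-tail regiochemistry is needed in all three C–C bond formations and should follow from the uniform polarisation of ynol ethers, each new bond joining a nucleophilic β-carbon (C1, C5, C3) to an electrophilic oxygen-bearing α-carbon (C6, C4, C2), which is also the least congested arrangement because no two ethoxy or two benzyl groups become neighbours. The 2:1 cross-selection should be secured by sterics and concentration: the tetrasubstituted rhodacycle from two molecules of 9 should accept the small terminal alkyne 7 far more readily than a third molecule of 9, syringe-pump addition keeps 7 too dilute to homotrimerise, and the aryl C–Br bonds are not expected to add oxidatively to the cationic rhodium complex at room temperature.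

Step 7
Reactants: 10 2,4-bis[(2,3-dibromo-4,5-dimethoxyphenyl)methyl]-1,3,5-triethoxybenzene
Product: 11 1-bromo-3,5-bis[(2,3-dibromo-4,5-dimethoxyphenyl)methyl]-2,4,6-triethoxybenzene
Conditions: NBS (1.05 equiv), MeCN, 0 °C, dark
Reagents that add atoms: N-bromosuccinimide, O=C1CCC(=O)N1Br
Why: Electrophilic aromatic bromination: the single free position of the central ring (C3), activated by two ortho and one para ethoxy groups, is far more nucleophilic than the remaining C–H of the dibrominated outer rings, and dark polar conditions suppress radical benzylic bromination.

Step 8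
Reactants: 11 1-bromo-3,5-bis[(2,3-dibromo-4,5-dimethoxyphenyl)methyl]-2,4,6-triethoxybenzene
Product: 12 vidalol B, 2-bromo-4,6-bis[(2,3-dibromo-4,5-dihydroxyphenyl)methyl]benzene-1,3,5-triol
Conditions: BBr3 (12 equiv), CH2Cl2, −78 °C to rt; then ice-water
Reagents that add atoms: none
Why: Lewis-acid-mediated aryl ether cleavage with BBr3 (ether–borane adduct, then SN2 attack of bromide on methyl or ethyl), the standard last step for polybrominated phenols, which should leave aryl C–Br and diarylmethane C–C bonds intact at or below room temperature.

**Compound list**

1 | vanillin (4-hydroxy-3-methoxybenzaldehyde) | COc1cc(C=O)ccc1O | starting material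
2 | 5-bromovanillin (3-bromo-4-hydroxy-5-methoxybenzaldehyde) | COc1cc(C=O)cc(Br)c1O | intermediate
3 | 2,3-dibromo-4-hydroxy-5-methoxybenzaldehyde | COc1cc(C=O)c(Br)c(Br)c1O | intermediate
4 | 2,3-dibromo-4,5-dimethoxybenzaldehyde | COc1cc(C=O)c(Br)c(Br)c1OC | intermediate
5 | (2,3-dibromo-4,5-dimethoxyphenyl)methanol | COc1cc(CO)c(Br)c(Br)c1OC | intermediate
6 | 2,3-dibromo-1-(bromomethyl)-4,5-dimethoxybenzene | COc1cc(CBr)c(Br)c(Br)c1OC | intermediate
7 | ethoxyacetylene | CCOC#C | starting material
8 | lithium ethoxyacetylide | CCOC#C[Li] | intermediate
9 | 2,3-dibromo-1-(3-ethoxyprop-2-yn-1-yl)-4,5-dimethoxybenzene | CCOC#CCc1cc(OC)c(OC)c(Br)c1Br | intermediate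
10 | 2,4-bis[(2,3-dibromo-4,5-dimethoxyphenyl)methyl]-1,3,5-triethoxybenzene | CCOc1cc(OCC)c(Cc2cc(OC)c(OC)c(Br)c2Br)c(OCC)c1Cc1cc(OC)c(OC)c(Br)c1Br | intermediate
11 | 1-bromo-3,5-bis[(2,3-dibromo-4,5-dimethoxyphenyl)methyl]-2,4,6-triethoxybenzene | CCOc1c(Br)c(OCC)c(Cc2cc(OC)c(OC)c(Br)c2Br)c(OCC)c1Cc1cc(OC)c(OC)c(Br)c1Br | intermediate
12 | vidalol B, 2-bromo-4,6-bis[(2,3-dibromo-4,5-dihydroxyphenyl)methyl]benzene-1,3,5-triol | Oc1cc(Cc2c(O)c(Br)c(O)c(Cc3cc(O)c(O)c(Br)c3Br)c2O)c(Br)c(Br)c1O | target

**Step count and risks**

Total step count: 8. Longest linear sequence: 8 steps (vanillin 1 to vidalol B 12).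

Steps most likely to fail:

1. Step 6 (proposed new method). The cross-trimerisation may be diverted by homotrimerisation of ethoxyacetylene, by formation of the 1:2 cross-trimer, by head-to-head coupling, or by failure of the hindered internal ynol ether to enter the rhodacycle. The fallback uses known chemistry and sets out from benzylic alcohol 5. A two-fold dehydrative Friedel–Crafts benzylation of commercial 1,3,5-triethoxybenzene (CCOc1cc(OCC)cc(OCC)c1) with 5 (2 equiv; Bi(OTf)3 cat., MeNO2, rt) would first give 2-[(2,3-dibromo-4,5-dimethoxyphenyl)methyl]-1,3,5-triethoxybenzene F1. A second benzylation at either of its two equivalent free positions should then give compound 10, where the route is rejoined. Over-benzylation would be limited by stoichiometry and crowding.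

2. Step 5. Substitution at the ortho-brominated benzylic centre may be sluggish, and the basic medium may isomerise the propargylic ynol ether to an allenyl ether. The fallback sets out from benzyl bromide 6 and ethoxyacetylene 7 and forms the C–C bond under neutral conditions by Stille coupling. Lithium ethoxyacetylide 8 would be quenched with Bu3SnCl to give tributyl(ethoxyethynyl)stannane F2. F2 would then be coupled with 6 (Pd2(dba)3, P(2-furyl)3, THF, 50 °C), the benzylic C–Br bond adding to zerovalent palladium much faster than the hindered aryl C–Br bonds. The route is rejoined at compound 9.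

3. Step 8. Cleavage of the seven ethers may stop short, or the HBr released on quench may cause loss or migration of the bromine on the very electron-rich central ring. The fallback sets out from compound 10 and reverses the order of the last two operations. BBr3 cleavage of 10 would give 2,4-bis[(2,3-dibromo-4,5-dihydroxyphenyl)methyl]benzene-1,3,5-triol F3. Its single free phloroglucinol position would then be brominated with NBS (1.0 equiv, MeCN, −40 °C), this position reacting far faster than the electron-poor dibromocatechol rings. The route is rejoined at target 12.

**Further compounds**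

F1 | step 6 | 2-[(2,3-dibromo-4,5-dimethoxyphenyl)methyl]-1,3,5-triethoxybenzene | CCOc1cc(OCC)c(Cc2cc(OC)c(OC)c(Br)c2Br)c(OCC)c1
F2 | step 5 | tributyl(ethoxyethynyl)stannane | CCOC#C[Sn](CCCC)(CCCC)CCCC
F3 | step 8 | 2,4-bis[(2,3-dibromo-4,5-dihydroxyphenyl)methyl]benzene-1,3,5-triol | Oc1cc(O)c(Cc2cc(O)c(O)c(Br)c2Br)c(O)c1Cc1cc(O)c(O)c(Br)c1Br
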